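The earlier runs and the new flask come from a simulation on assumed constants; the scatter is artificial.

The ratio I watch is the J budget, J charged less D charged, over L charged: 93.0 % in this flask.

the same everywhere: L 0.020 M

| charge | J | D | remark | time |
|---|---|---|---|---|
| dusk | 0.0095 M | 0.40 mM | run made earlier |  |
| winter | 0.038 M | 0.40 mM | run made earlier |  |
| flask | 0.0190 M | 0.400 mM |  | 20 h |

| run | time / h | X / % | G / % |
|---|---|---|---|
| dusk | 3.00 | 9.3 | 9.4 |
| dusk | 6.00 | 15.8 | 18.4 |
| dusk | 8.00 | 17.2 | 22.2 |
| dusk | 12.0 | 21.6 | 25.8 |
| dusk | 15.0 | 22.8 | 28.0 |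
| dusk | 20.0 | 23.7 | 28.8 |
| winter | 3.00 | 8.1 | 28.8 |
| winter | 6.00 | 9.4 | 53.3 |
| winter | 8.00 | 9.1 | 64.1 |
| winter | 12.0 | 9.2 | 76.6 |
| winter | 15.0 | 9.0 | 82.7 |
| winter | 20.0 | 7.8 | 87.4 |

(scatter of a reading: 0.5 percentage points)
- how much X the flask holds at 20 h, in percent of the L charged
- how much G the flask holds at 20 h, in percent of the L charged
- concentration of J at 20 h, in M
- in percentages every species weighs as the L in it: one X counts as two
- for G the E are counted in
- candidate steps: Q -> G; L + J -> Q; J + D -> Z; L + Q -> X; J + G <-> E

1. The steps on offer: L and J give Q; Q gives G, or with L gives X; J and D give Z; J and G give E, reversibly. So each G costs one J, each X one J though it counts as two L, and each E a second J. I charge D its whole amount to J. This gives G + X/2 + rest = budget, where the rest is Q, E and free J.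

2. First readings: after 3.00 h, G reads 9.4 % in dusk and 28.8 % in winter, 3.06 times as much at 4.00 times the J. X reads 9.3 % in dusk and 8.1 % in winter, but winter's X is by then close to its later readings and dusk's is still climbing, so this pair says little about how X answers to cJ at the very start.

3. Middle: winter's X reads 9.4 % at 6.00 h and 7.8 % at 20.0 h, while dusk's climbs to 23.7 %. I expect this flask to keep L longer than winter and hold more Q than dusk, so my first answer for X is dusk's value.

4. End, first round: with no rest, G is 81.1 %, and with X that makes 105 %, more than the L charged. The rest cannot be ignored.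

5. Second round: dusk's budget is 45.5 %, its rest reads 4.8 percentage points, and L with Q still stands at 47.5 %, so there J is the limiting reagent. That is 0.168 of rest per G. Put back, G is 69.5 %, with a rest of 0.00234 M, of which cJ is some part. More free J here could raise that share and lower G.

6. The forecast, whose G stands above mine and whose X below, gives 18 % of X, 75 % of G and 4.000 × 10⁻⁴ M of J, holding that “J is consumed stoichiometrically”.

The flask gives 23.5 % of X, 58.1 % of G and 2.45 × 10⁻⁴ M of J.

    Q → G (k = 0.170 /h)
    L + J → Q (k = 44.0 /M/h)
    J + D → Z (k = 500 /M/h)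
    L + Q → X (k = 5.80 /M/h)
    J + G ⇌ E, settled at all times (K = 2000 /M)

Here 93.0 % less G and half of X leaves a rest of 23 points, of which E is 19.1 %; that is 0.398 per G, against dusk's reading of 0.168. The same flask with 0.0016 M of D has a budget of 87.0 %. Its G of 54.7 % and X of 24.3 % leave a rest of 20 points, with D at 0 % and E at 16.4 %.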